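The earlier runs and the new flask stem from a simulated flask from invented constants; the scatter is artificial.

Slowness is what I look for first in these flasks, where reagent adds to substrate, so I set out the charges and the earlier runs.

all flasks: substrate 20 mM
- Friday's: reagent 13 mM; run made earlier
- Wednesday's: reagent 65 mM; run made earlier
- summer: reagent 25.0 mM; time 3.0 min
- dawn: reagent 40.0 mM; time 3.0 min
- noon: reagent 50.0 mM; time 3.0 min
- autumn: reagent 80.0 mM; time 3.0 min

| run | time / s | bis adduct / % | substrate / % |
|---|---|---|---|
| Friday's | 25.0 | 1 | 34 |
| Friday's | 50.0 | 0 | 35 |
| Friday's | 60.0 | 3 | 36 |
| Friday's | 90.0 | 3 | 36 |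
| Wednesday's | 10.0 | 13 | 0 |
| Wednesday's | 15.0 | 20 | 4 |
| Wednesday's | 40.0 | 21 | 0 |
| Wednesday's | 90.0 | 13 | 0 |

(standard deviation of a reading: 2 percentage points)

* amount of bis adduct at the end, in percent of the substrate charged for summer, dawn, noon, autumn, in this order
* how that number moves from the first to the last of them (hardly changes / rises all the way / falls, then rises / rises, then falls / falls all the way)

- "hardly changes" means that all values lie within two and a half points (for a concentration: within two and a half percent of the largest)

The first addition shows little slowness. Friday's flask has 0.650 equivalents of reagent, and its substrate reads 34% by 25.0 s, close to the 35.0% that one reagent per substrate leaves. I take that product to be the mono adduct, and the bis adduct to need a further reagent.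

So I fold the charges into one number, the excess equivalents E, the reagent charged beyond the substrate, per substrate charged. For summer, E is 0.250. Friday's E is −0.350, and its bis adduct reads no more than 3%, near the scatter of 2 percentage points. Wednesday's E is 2.25, and its bis adduct reads 21% at 40.0 s.

Dawn, noon and autumn have E of 1.00, 1.50 and 3.00. Summer's E is smaller than Wednesday's, so less reagent stands beyond the first addition to make bis adduct. Autumn's reagent is higher than Wednesday's, and Wednesday's bis adduct has already dropped to 13% at 90.0 s, while the asked time is twice that. I therefore expect low ends and a higher middle. But one number isn't enough: Wednesday's E stays put while its reading falls, so E gives me the direction of the row, not its height.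

The forecast gives 14%, 21%, 16% and 3%, and says “The yield rises, then falls”.

The flasks give 3.60%, 7.85%, 7.17% and 2.18%: rises, then falls. The row turns at 41 mM of reagent, an E of 1.05.

    reagent + mono adduct → bis adduct (k = 0.520 M⁻¹ s⁻¹)
    substrate + reagent → mono adduct (k = 16.0 M⁻¹ s⁻¹)
    reagent + bis adduct → tris adduct (k = 0.880 M⁻¹ s⁻¹)
    bis adduct → over-reaction product (k = 0.0150 s⁻¹)

In summer, the half-life of bis adduct by conversion into over-reaction product alone is 0.77 min, short against the 3.0 min. At 3.00 min in summer, this step uses bis adduct 23 times as fast as the step to tris adduct. With summer's E of 0.250, over-reaction product stands at 14.0% of the substrate charged at 3.00 min, and bis adduct at 3.60%. In autumn, with E at 3.00, tris adduct stands at 65.7% at 3.00 min, and bis adduct at 2.18%.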